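**Plan**

- The target is a 19-membered bis(bibenzyl) with ring A (4-hydroxy-3-aryloxyphenyl), ring B (meta-phenylene), ring C (the catechol ring) and ring D (para-phenylene). It has no stereocentre.
- Retrosynthesis first removes the three O-methyl groups and re-oxidises the ring B benzylic carbon of the B–C bridge to a ketone. It then cuts the ring C aryl–CH2 bond: that CH2 is the α-carbon of an acetyl group on ring B, so the bond comes from a ketone enolate and a ring C bromide.
- Next the CH2–CH2 bond of the A–D bridge is cut (Wittig olefination, then hydrogenation), then the two diaryl ether C–O bonds (A–O–B by Chan–Lam coupling, C–O–D by SNAr).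
- Forward: an AB keto aldehyde and a CD phosphonium salt are made separately and joined to one open chain. The only ring formed, the macrocycle, closes in the enolate arylation; the carbonyl is then removed and the methyl ethers are cleaved.
- Stereochemistry: none to set. The stilbene geometry is erased by hydrogenation, and the carbinol centre that appears during the ionic reduction is removed in the same flask.

Key step: step 7

Assumption: the 19-membered ring is taken as conformationally mobile at room temperature, so no atropisomer has to be controlled, and 5-bromo-2,3-dimethoxyphenol is bought as such.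

**Step 1**
Reactants: 1 isovanillin (3-hydroxy-4-methoxybenzaldehyde); 2 3-acetylphenylboronic acid
Product: 3 3-(3-acetylphenoxy)-4-methoxybenzaldehyde (AB keto aldehyde)
Conditions: Cu(OAc)2 (2 equiv), pyridine, 4 Å molecular sieves, CH2Cl2, air, rt
Reagents that add atoms: none
Why: Chan–Lam oxidative O-arylation joins the phenol of 1 to the arylboronic acid at room temperature under a weak amine base, so the aldehyde and the enolisable methyl ketone are never exposed to aldol conditions.

**Step 2**
Reactants: 4 5-bromo-2,3-dimethoxyphenol; 5 4-fluorobenzaldehyde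
Product: 6 4-(5-bromo-2,3-dimethoxyphenoxy)benzaldehyde (CD aldehyde)
Conditions: K2CO3, DMF, 110 °C
Reagents that add atoms: none
Why: Nucleophilic aromatic substitution (SNAr, addition–elimination) works because the para-formyl group activates the C–F bond toward the phenol under carbonate base, whereas the bromide on the electron-rich ring C is not activated and remains.

**Step 3**
Reactants: 6 4-(5-bromo-2,3-dimethoxyphenoxy)benzaldehyde
Product: 7 [4-(5-bromo-2,3-dimethoxyphenoxy)phenyl]methanol (CD benzyl alcohol)
Conditions: NaBH4, MeOH/THF, 0 °C
Reagents that add atoms: none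
Why: Borohydride reduction of an aromatic aldehyde to the benzylic alcohol leaves the aryl bromide and the ethers untouched.

**Step 4**
Reactants: 7 [4-(5-bromo-2,3-dimethoxyphenoxy)phenyl]methanol
Product: 8 [4-(5-bromo-2,3-dimethoxyphenoxy)benzyl]triphenylphosphonium bromide (CD phosphonium salt)
Conditions: PPh3·HBr, MeCN, reflux
Reagents that add atoms: triphenylphosphine hydrobromide, [Br-].c1ccc(cc1)[PH+](c1ccccc1)c1ccccc1
Why: Direct phosphonium salt formation from a benzylic alcohol is an acid-promoted substitution in which the para-aryloxy group stabilises the benzylic cation that triphenylphosphine captures, so no separate benzyl halide is needed.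

**Step 5**
Reactants: 8 [4-(5-bromo-2,3-dimethoxyphenoxy)benzyl]triphenylphosphonium bromide; 3 3-(3-acetylphenoxy)-4-methoxybenzaldehyde
Product: 10 1-[3-(5-{2-[4-(5-bromo-2,3-dimethoxyphenoxy)phenyl]ethenyl}-2-methoxyphenoxy)phenyl]ethanone (seco keto stilbene as E/Z mixture), via benzylic ylide 9 (not isolated)
Conditions: K2CO3, 18-crown-6 (cat.), CH2Cl2, reflux
Reagents that add atoms: none
Why: In this Wittig olefination the semi-stabilised benzylic ylide 9, formed in low concentration by solid carbonate, adds to the aldehyde far faster than to the aryl methyl ketone, and carbonate in CH2Cl2 is too weak to enolise the ketone; the alkene geometry does not matter.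

**Step 6**
Reactants: 10 seco keto stilbene (E/Z mixture)
Product: 11 1-[3-(5-{2-[4-(5-bromo-2,3-dimethoxyphenoxy)phenyl]ethyl}-2-methoxyphenoxy)phenyl]ethanone (seco bromo ketone)
Conditions: H2 (1 atm), Pd/C (10 wt%), Ph2S (0.01 equiv), EtOAc, rt
Reagents that add atoms: none
Why: Catalytic hydrogenation over Pd/C poisoned with diphenyl sulfide saturates the disubstituted alkene while the sulfide suppresses hydrogenolysis of the aryl bromide and reduction of the aryl ketone, and it avoids sulfonylhydrazide-derived diimide, which would condense with the ketone.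

**Step 7**
Reactants: 11 seco bromo ketone
Product: 14 macrocyclic deoxybenzoin (19-membered ring with C=O on ring B and CH2 on ring C; three OMe groups), via seco sodium enolate 12 (not isolated), via macrocyclic sodium enolate 13 (not isolated)
Conditions: Pd2(dba)3 (5 mol%), Xantphos (12 mol%), NaOtBu (2.5 equiv), THF, 65 °C, 11 added by syringe pump over 12 h (final 0.002 M); then 1 M HCl
Reagents that add atoms: none
Why: The ring C C–Br bond adds oxidatively to the zerovalent palladium–Xantphos complex, the sodium enolate 12 of the ring B acetyl group replaces bromide on the resulting arylpalladium bromide (divalent palladium), and reductive elimination from the carbon-bound arylpalladium enolate forms the ring C aryl–CH2 bond. The closest known reaction is the intermolecular palladium-catalysed α-arylation of aryl methyl ketones by aryl bromides with this same catalyst and base, used here in its intramolecular form. The 19-membered ring closes end to end by C–C reductive elimination from a 20-membered palladacycle, which the two diaryl ether hinges and the saturated A–D bridge should let the chain reach without strain; no stereocentre is formed. Ring closure has to win over chain growth, and slow addition of 11 to the catalyst keeps the standing concentration of open-chain bromide low enough for that. Site selectivity needs no control because the acetyl methyl group is the only enolisable position and the ring C bromide the only halide, and the wide bite angle of Xantphos speeds the reductive elimination. A second arylation is held back because the deoxybenzoin is at once deprotonated to the stabilised, more hindered enolate 13, which persists until the acid quench.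

**Step 8**
Reactants: 14 macrocyclic deoxybenzoin
Product: 16 macrocyclic trimethyl ether (B–C bridge now CH2–CH2), via macrocyclic carbinol 15 (not isolated)
Conditions: Et3SiH (5 equiv), CF3CO2H, 0 °C to 50 °C
Reagents that add atoms: none
Why: In this ionic hydrogenation the protonated aryl ketone takes hydride from the silane to give carbinol 15, which ionises in CF3CO2H to a benzylic cation that is reduced again; a hydride shift or elimination within the two-carbon bridge would lead to the same ethano bridge, and the ethers are inert.

**Step 9**
Reactants: 16 macrocyclic trimethyl ether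
Product: 18 target CNP0495401.0 (macrocyclic bis(bibenzyl) with one OH on ring A and two on ring C), via tris(dibromoboryl) ether 17 (not isolated)
Conditions: BBr3 (6 equiv), CH2Cl2, −78 °C to rt; then H2O
Reagents that add atoms: none
Why: BBr3 ether cleavage (bromide attack on the O-methyl carbon of the boron–ether complex) removes all three methyl groups, whereas the diaryl ethers offer no alkyl carbon for bromide and stay intact.

**Compound list**

1 | isovanillin (3-hydroxy-4-methoxybenzaldehyde) | COc1ccc(C=O)cc1O | starting material
2 | 3-acetylphenylboronic acid | CC(=O)c1cccc(c1)B(O)O | starting material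
3 | 3-(3-acetylphenoxy)-4-methoxybenzaldehyde (AB keto aldehyde) | CC(=O)c1cccc(Oc2cc(C=O)ccc2OC)c1 | intermediate
4 | 5-bromo-2,3-dimethoxyphenol | COc1cc(Br)cc(O)c1OC | starting material
5 | 4-fluorobenzaldehyde | O=Cc1ccc(F)cc1 | starting material
6 | 4-(5-bromo-2,3-dimethoxyphenoxy)benzaldehyde (CD aldehyde) | COc1cc(Br)cc(Oc2ccc(C=O)cc2)c1OC | intermediate
7 | [4-(5-bromo-2,3-dimethoxyphenoxy)phenyl]methanol (CD benzyl alcohol) | COc1cc(Br)cc(Oc2ccc(CO)cc2)c1OC | intermediate
8 | [4-(5-bromo-2,3-dimethoxyphenoxy)benzyl]triphenylphosphonium bromide (CD phosphonium salt) | COc1cc(Br)cc(Oc2ccc(C[P+](c3ccccc3)(c3ccccc3)c3ccccc3)cc2)c1OC.[Br-] | intermediate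
9 | [4-(5-bromo-2,3-dimethoxyphenoxy)benzylidene]triphenylphosphorane (benzylic ylide) | COc1cc(Br)cc(Oc2ccc(C=P(c3ccccc3)(c3ccccc3)c3ccccc3)cc2)c1OC | intermediate
10 | 1-[3-(5-{2-[4-(5-bromo-2,3-dimethoxyphenoxy)phenyl]ethenyl}-2-methoxyphenoxy)phenyl]ethanone (seco keto stilbene, E/Z mixture) | CC(=O)c1cccc(Oc2cc(C=Cc3ccc(Oc4cc(Br)cc(OC)c4OC)cc3)ccc2OC)c1 | intermediate
11 | 1-[3-(5-{2-[4-(5-bromo-2,3-dimethoxyphenoxy)phenyl]ethyl}-2-methoxyphenoxy)phenyl]ethanone (seco bromo ketone) | CC(=O)c1cccc(Oc2cc(CCc3ccc(Oc4cc(Br)cc(OC)c4OC)cc3)ccc2OC)c1 | intermediate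
12 | seco sodium enolate (sodium enolate of the acetyl group of 11) | [Na+].[O-]C(=C)c1cccc(Oc2cc(CCc3ccc(Oc4cc(Br)cc(OC)c4OC)cc3)ccc2OC)c1 | intermediate
13 | macrocyclic sodium enolate (sodium enolate of 14, enolate geometry not defined) | [Na+].COc1ccc2cc1Oc1cccc(c1)C([O-])=Cc1cc(OC)c(OC)c(c1)Oc1ccc(cc1)CC2 | intermediate
14 | macrocyclic deoxybenzoin (19-membered ring; C=O attached to ring B, CH2 attached to ring C; OMe on ring A and two OMe on ring C) | COc1ccc2cc1Oc1cccc(c1)C(=O)Cc1cc(OC)c(OC)c(c1)Oc1ccc(cc1)CC2 | intermediate
15 | macrocyclic carbinol (racemic; CH(OH) attached to ring B) | COc1ccc2cc1Oc1cccc(c1)C(O)Cc1cc(OC)c(OC)c(c1)Oc1ccc(cc1)CC2 | intermediate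
16 | macrocyclic trimethyl ether (tri-O-methyl ether of the target) | COc1ccc2cc1Oc1cccc(c1)CCc1cc(OC)c(OC)c(c1)Oc1ccc(cc1)CC2 | intermediate
17 | tris(dibromoboryl) ether of the target | BrB(Br)Oc1ccc2cc1Oc1cccc(c1)CCc1cc(OB(Br)Br)c(OB(Br)Br)c(c1)Oc1ccc(cc1)CC2 | intermediate
18 | target CNP0495401.0 (macrocyclic bis(bibenzyl) triol) | Oc1ccc2cc1Oc1cccc(c1)CCc1cc(O)c(O)c(c1)Oc1ccc(cc1)CC2 | target

**Step count and risks**

Total step count: 9. Longest linear sequence: 8 steps (steps 2 to 9, from 4 and 5); step 1 is a one-step branch.

Steps most likely to fail: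

1. Step 7. Chain growth by intermolecular arylation, aldol-type self-condensation of the enolate, or hydrodebromination may outrun the slow closure of the large ring. Fallback: setting out from seco bromo ketone 11, NaBH4 in MeOH/THF would reduce the acetyl group to the racemic seco bromo carbinol F1. Dehydration with the Burgess reagent in toluene at 80 °C would give the ring B styrene, the seco bromo styrene F2. Hydroboration with 9-BBN-H in THF would give the primary seco B-alkyl-9-BBN F3, which would not be isolated but added slowly to PdCl2(dppf) and aqueous Cs2CO3 in THF/DMF at 60 °C. This B-alkyl Suzuki–Miyaura macrocyclisation forms the same ring C aryl–CH2 bond without an enolate and would give the trimethyl ether directly. It comes back to the route at 16, so step 8 is not needed.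

2. Step 6. Hydrogenolysis of the C–Br bond or reduction of the aryl ketone may compete with saturation of the alkene, or the poisoned catalyst may stall before the stilbene is consumed. Fallback: setting out from phosphonium salt 8 and isovanillin 1, silylation of 1 (tBuMe2SiCl, imidazole, DMF) would give 3-(tert-butyldimethylsilyloxy)-4-methoxybenzaldehyde F4. Wittig reaction of F4 with 8 (K2CO3, 18-crown-6, CH2Cl2, reflux) would give the silyl stilbene F5. Diimide from TsNHNH2 and NaOAc (DME/H2O, reflux) would saturate the alkene without touching the bromide and give the silyl bibenzyl F6; no ketone is present at this stage. Bu4NF in THF would free the ring A phenol of the bibenzyl phenol F7. Chan–Lam coupling of F7 with boronic acid 2 (Cu(OAc)2, pyridine, 4 Å molecular sieves, CH2Cl2, air, rt) would then install the acetylphenyl ring last and come back to the route at 11.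

3. Step 8. The second ionisation may stall because the benzylic cation next to ring B has no para donor, leaving the reduction at the carbinol stage, or the cation may alkylate an electron-rich ring. Fallback: setting out from macrocyclic deoxybenzoin 14, Wolff–Kishner reduction (N2H4·H2O, KOH, diethylene glycol, 130 °C then 200 °C) would pass through the macrocyclic hydrazone F8 and lose dinitrogen under base, with no cation involved. It comes back to the route at 16; any partial O-demethylation under the hot base would be harmless because step 9 removes all methyl groups.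

**Further compounds**

F1 | step 7 | seco bromo carbinol, 1-[3-(5-{2-[4-(5-bromo-2,3-dimethoxyphenoxy)phenyl]ethyl}-2-methoxyphenoxy)phenyl]ethanol (racemic) | CC(O)c1cccc(Oc2cc(CCc3ccc(Oc4cc(Br)cc(OC)c4OC)cc3)ccc2OC)c1
F2 | step 7 | seco bromo styrene (ring B vinyl in place of acetyl) | C=Cc1cccc(Oc2cc(CCc3ccc(Oc4cc(Br)cc(OC)c4OC)cc3)ccc2OC)c1
F3 | step 7 | seco B-alkyl-9-BBN (ring B CH2CH2–B of 9-borabicyclo[3.3.1]nonane) | COc1ccc(CCc2ccc(Oc3cc(Br)cc(OC)c3OC)cc2)cc1Oc1cccc(CCB2C3CCCC2CCC3)c1
F4 | step 6 | 3-(tert-butyldimethylsilyloxy)-4-methoxybenzaldehyde | COc1ccc(C=O)cc1O[Si](C)(C)C(C)(C)C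
F5 | step 6 | silyl stilbene (E/Z mixture; ring A OTBS, rings C and D as in 8) | COc1ccc(C=Cc2ccc(Oc3cc(Br)cc(OC)c3OC)cc2)cc1O[Si](C)(C)C(C)(C)C
F6 | step 6 | silyl bibenzyl | COc1ccc(CCc2ccc(Oc3cc(Br)cc(OC)c3OC)cc2)cc1O[Si](C)(C)C(C)(C)C
F7 | step 6 | bibenzyl phenol, 5-{2-[4-(5-bromo-2,3-dimethoxyphenoxy)phenyl]ethyl}-2-methoxyphenol | COc1ccc(CCc2ccc(Oc3cc(Br)cc(OC)c3OC)cc2)cc1O
F8 | step 8 | macrocyclic hydrazone of 14 | COc1ccc2cc1Oc1cccc(c1)C(=NN)Cc1cc(OC)c(OC)c(c1)Oc1ccc(cc1)CC2
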